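The route rests on the C12–C13 disconnection, the junction between the sp3 terminus of the C11–C12 tether on C9 (ring B) and the sp2 β-carbon C13 of the C13=C14–C15 enoate. In one operation a stereoretentive Negishi coupling joins the complete ent-decalin, as its C12 alkylzinc, to methyl (E)-3-(triflyloxy)but-2-enoate and delivers the whole side chain with the 13E geometry. The precursor is a 12-bromo-8-oxo decalin carrying C4, C5, C9, C10 and the 18-acetate; it arises from a Sharpless-epoxide-initiated cationic bicyclisation terminated by an α-acyl-γ-butyrolactone, whose O–CH2 carbon becomes C12. The C8 ketone is converted into the 6,8(17)-diene afterwards.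

Key step: step 12

Remark: the target is read as the ent-labdane methyl (13E)-18-acetoxy-ent-labda-6,8(17),13-trien-15-oate, (4S,5S,9R,10S), with the C4 methyl cis and the CH2OAc group trans to the C10 methyl. Labdane numbering is used for all decalins, and "cis/trans" refer to the C10 methyl. The C9 configuration drawn for the spiro-lactones is the one expected from the chelated enol and is erased in step 10.

Step 1
Reactants: 1 geranyl acetate
Product: 2 (2E,6E)-8-hydroxy-3,7-dimethylocta-2,6-dien-1-yl acetate
Conditions: SeO2 (cat.), t-BuOOH, salicylic acid (cat.), CH2Cl2, 0 °C → rt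
Reagents that add atoms: tert-butyl hydroperoxide CC(C)(C)OO (oxygen relayed through catalytic SeO2)
Why: SeO2-catalysed allylic hydroxylation (ene reaction, then [2,3]-sigmatropic shift) should be selective for the (E)-methyl of the electron-rich terminal alkene, because the 2,3-alkene is deactivated by its allylic acetate.

Step 2
Reactants: 2 (2E,6E)-8-hydroxy-3,7-dimethylocta-2,6-dien-1-yl acetate
Product: 3 (2E)-5-[(2R,3R)-3-(hydroxymethyl)-3-methyloxiran-2-yl]-3-methylpent-2-en-1-yl acetate
Conditions: Ti(OiPr)4 (cat.), D-(−)-diethyl tartrate (cat.), t-BuOOH, 4 Å MS, CH2Cl2, −20 °C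
Reagents that add atoms: tert-butyl hydroperoxide CC(C)(C)OO
Why: Sharpless asymmetric epoxidation of the (E)-2-methyl allylic alcohol, in which the Ti/D-(−)-tartrate catalyst selects the alkene face that gives the (2R,3R)-epoxide (mirror image of the L-(+)-tartrate outcome); this is the only enantio-determining step, and the acetate-bearing alkene has no directing hydroxyl.

Step 3
Reactants: 3 (2E)-5-[(2R,3R)-3-(hydroxymethyl)-3-methyloxiran-2-yl]-3-methylpent-2-en-1-yl acetate
Product: 4 (2E)-5-[(2R,3R)-3-{[(tert-butyldimethylsilyl)oxy]methyl}-3-methyloxiran-2-yl]-3-methylpent-2-en-1-yl acetate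
Conditions: TBSCl, imidazole, CH2Cl2, 0 °C → rt
Reagents that add atoms: tert-butyldimethylsilyl chloride CC(C)(C)[Si](C)(C)Cl
Why: Imidazole-assisted silylation masks the primary hydroxyl as a non-participating group for the bromination, the dianion alkylation and the cationic cyclisation, without touching a stereocentre.

Step 4
Reactants: 4 (2E)-5-[(2R,3R)-3-{[(tert-butyldimethylsilyl)oxy]methyl}-3-methyloxiran-2-yl]-3-methylpent-2-en-1-yl acetate
Product: 5 (2E)-5-[(2R,3R)-3-{[(tert-butyldimethylsilyl)oxy]methyl}-3-methyloxiran-2-yl]-3-methylpent-2-en-1-ol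
Conditions: K2CO3 (cat.), MeOH, 0 °C
Reagents that add atoms: none
Why: Base-catalysed transesterification with methanol removes the allylic acetate, while the trisubstituted epoxide and the silyl ether are stable to catalytic carbonate.

Step 5
Reactants: 5 (2E)-5-[(2R,3R)-3-{[(tert-butyldimethylsilyl)oxy]methyl}-3-methyloxiran-2-yl]-3-methylpent-2-en-1-ol
Product: 7 {[(2R,3R)-3-[(3E)-5-bromo-3-methylpent-3-en-1-yl]-2-methyloxiran-2-yl]methoxy}(tert-butyl)dimethylsilane, via allylic mesylate 6 (not isolated)
Conditions: MsCl, Et3N, THF, −40 °C; then LiBr, THF, −40 → 0 °C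
Reagents that add atoms: lithium bromide [Li+].[Br-]; methanesulfonyl chloride CS(=O)(=O)Cl (carried only in 6)
Why: Mesylation and SN2 displacement by bromide at low temperature should give the primary allylic bromide without allylic transposition, alkene isomerisation or epoxide opening.

Step 6
Reactants: 7 {[(2R,3R)-3-[(3E)-5-bromo-3-methylpent-3-en-1-yl]-2-methyloxiran-2-yl]methoxy}(tert-butyl)dimethylsilane; 8 2-acetylbutyrolactone (3-acetyloxolan-2-one)
Product: 10 3-[(4E)-7-[(2R,3R)-3-{[(tert-butyldimethylsilyl)oxy]methyl}-3-methyloxiran-2-yl]-5-methylhept-4-enoyl]oxolan-2-one (epimers at the lactone α-carbon), via dianion 9 (not isolated)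
Conditions: 8, NaH then n-BuLi, THF, 0 °C; then 7, 0 °C → rt; aq NH4Cl
Reagents that add atoms: none
Why: γ-Alkylation of a β-dicarbonyl dianion, in which the more basic terminal carbanion attacks the primary allylic bromide by SN2 with retention of the (E)-alkene and without touching the hindered epoxide; the lactone α-carbon stays a mobile stereocentre.

Step 7
Reactants: 10 3-[(4E)-7-[(2R,3R)-3-{[(tert-butyldimethylsilyl)oxy]methyl}-3-methyloxiran-2-yl]-5-methylhept-4-enoyl]oxolan-2-one
Product: 11 hydroxy spiro keto lactone: trans-decalin-8-one whose C9 is the spiro α-carbon of a γ-butyrolactone (C9–C11H2–C12H2–O–C(=O)–C9); 3-OH equatorial and cis, C4 methyl cis, CH2OTBS (C18) trans, H5 trans, lactone C=O cis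
Conditions: SnCl4, CH2Cl2, −78 → −30 °C; H2O quench
Reagents that add atoms: none
Why: Lewis-acid-promoted epoxy-polyene cyclisation with a β-dicarbonyl enol terminator, in which the activated epoxide is opened at tertiary C4 with inversion by the (E)-C5=C10 alkene through a chair–chair transition state, so that C3 (retained from the epoxide) dictates C4 (the (E)-CH2OTBS ends equatorial), C5 and C10 (trans-decalin), and the tin-chelated enol closes ring B through C9.

Step 8
Reactants: 11 hydroxy spiro keto lactone
Product: 12 3-O-(imidazol-1-ylthiocarbonyl) derivative of 11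
Conditions: 1,1'-thiocarbonyldiimidazole, DMAP (cat.), ClCH2CH2Cl, 70 °C
Reagents that add atoms: 1,1'-thiocarbonyldiimidazole S=C(n1ccnc1)n1ccnc1
Why: Thioacylation of the secondary alcohol gives the radical precursor for Barton–McCombie deoxygenation under neutral conditions that spare the enolisable ketone.

Step 9
Reactants: 12 3-O-(imidazol-1-ylthiocarbonyl) spiro keto lactone
Product: 13 3-deoxy spiro keto lactone (18-OTBS, C8 ketone, C9 spiro-γ-butyrolactone, other centres as in 11)
Conditions: n-Bu3SnH, AIBN (cat.), toluene, 110 °C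
Reagents that add atoms: none
Why: Barton–McCombie deoxygenation (stannyl radical addition to C=S, β-scission to the C3 radical, hydrogen transfer from the stannane) removes the C3 oxygen, while ketone, lactone and silyl ether are inert to the radical chain.

Step 10
Reactants: 13 3-deoxy spiro keto lactone
Product: 15 18-acetoxy-12-bromo-13,14,15,16,17-pentanor-ent-labdan-8-one (2-bromoethyl chain at C9 equatorial, cis), via bromo alcohol 14 (not isolated)
Conditions: HBr (33 wt% in AcOH), 25 → 65 °C; then Ac2O, 25 °C; aq NaHCO3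
Reagents that add atoms: hydrogen bromide Br; acetic anhydride CC(=O)OC(C)=O
Why: Acidic lactone cleavage and decarboxylation, in which bromide opens the protonated γ-lactone by SN2 at the unhindered O–CH2 carbon (C12), the β-keto acid loses CO2 and the enol ketonises under thermodynamic control to set C9 with the chain equatorial, while the acid removes the silyl ether and acetic anhydride acetylates the freed primary alcohol.

Step 11
Reactants: 16 methyl acetoacetate
Product: 17 methyl (E)-3-{[(trifluoromethyl)sulfonyl]oxy}but-2-enoate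
Conditions: Tf2O, aq Me4NOH, hexanes, 5 °C
Reagents that add atoms: trifluoromethanesulfonic anhydride O=S(=O)(OS(=O)(=O)C(F)(F)F)C(F)(F)F
Why: Enol triflation of a β-keto ester under non-chelating conditions (tetramethylammonium enolate, two-phase system) should place the triflate trans to the ester and so give the (E)-enol triflate that carries the side-chain geometry.

Step 12
Reactants: 15 18-acetoxy-12-bromo-13,14,15,16,17-pentanor-ent-labdan-8-one; 17 methyl (E)-3-{[(trifluoromethyl)sulfonyl]oxy}but-2-enoate
Product: 19 methyl (13E)-18-acetoxy-8-oxo-17-nor-ent-labd-13-en-15-oate, via alkylzinc bromide 18 (not isolated)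
Conditions: Zn dust, I2 (cat.), DMA, 70 °C; then 17, PdCl2(dppf) (cat.), THF/DMA, 25 → 45 °C
Reagents that add atoms: zinc [Zn] (carried only in 18)
Why: Zinc inserts into the primary C12–Br bond to give alkylzinc bromide 18, which is inert toward the C8 ketone and both esters; Pd(0) then adds oxidatively to the vinyl C–OTf bond of 17 with retention, and transmetalation from zinc and reductive elimination form the C12–C13 bond. The closest known reaction type is the Negishi sp3–sp2 coupling of functionalised alkylzinc halides with β-sulfonyloxy or β-halo enoates. No ring is closed and no stereocentre is created; the one new stereo-element, the C13=C14 (E) double bond, is controlled by the geometry of enol triflate 17, which is transferred with retention. The step needs reductive elimination to outrun β-hydride elimination from the alkylpalladium (H on C11), which the wide-bite-angle dppf ligand should secure, and chemoselectivity for the vinyl triflate over the ketone, which the low nucleophilicity of the alkylzinc bromide secures. The neutral conditions leave the epimerisable C9 centre and the γ-position of the new enoate untouched.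

Step 13
Reactants: 19 methyl (13E)-18-acetoxy-8-oxo-17-nor-ent-labd-13-en-15-oate
Product: 21 methyl (13E)-18-acetoxy-8-oxo-17-nor-ent-labda-6,13-dien-15-oate, via silyl enol ether 20 (not isolated)
Conditions: LiHMDS, THF, −78 °C; Me3SiCl; then Pd(OAc)2, MeCN, 25 °C
Reagents that add atoms: chlorotrimethylsilane C[Si](C)(C)Cl (carried only in 20)
Why: Saegusa–Ito oxidation, in which kinetic deprotonation by the hindered amide at the less substituted C7 of the ketone (far more acidic than the acetate and the enoate), O-silylation and Pd(II)-mediated dehydrosilylation with β-hydride elimination from C6 should give the 6-en-8-one regioselectively.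

Step 14
Reactants: 21 methyl (13E)-18-acetoxy-8-oxo-17-nor-ent-labda-6,13-dien-15-oate
Product: 22 methyl (13E)-18-acetoxy-ent-labda-6,8(17),13-trien-15-oate, (4S,5S,9R,10S)
Conditions: Zn, CH2Br2, TiCl4, THF/CH2Cl2, 0 → 25 °C
Reagents that add atoms: dibromomethane BrCBr
Why: Takai–Lombardo methylenation, in which the non-basic zinc/titanium methylene reagent adds 1,2 to the enone carbonyl and not to the two esters, should give the exocyclic C8=C17 methylene of the 6,8(17)-diene without epimerising C9.

Compound list
1 | geranyl acetate | CC(C)=CCC/C(C)=C/COC(C)=O | starting material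
2 | (2E,6E)-8-hydroxy-3,7-dimethylocta-2,6-dien-1-yl acetate | OC/C(C)=C/CC/C(C)=C/COC(C)=O | intermediate
3 | (2E)-5-[(2R,3R)-3-(hydroxymethyl)-3-methyloxiran-2-yl]-3-methylpent-2-en-1-yl acetate | OC[C@@]1(C)O[C@@H]1CC/C(C)=C/COC(C)=O | intermediate
4 | TBS ether of 3 | CC(C)(C)[Si](C)(C)OC[C@@]1(C)O[C@@H]1CC/C(C)=C/COC(C)=O | intermediate
5 | epoxy allylic alcohol (acetate of 4 removed) | CC(C)(C)[Si](C)(C)OC[C@@]1(C)O[C@@H]1CC/C(C)=C/CO | intermediate
6 | allylic mesylate of 5 | CC(C)(C)[Si](C)(C)OC[C@@]1(C)O[C@@H]1CC/C(C)=C/COS(C)(=O)=O | intermediate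
7 | {[(2R,3R)-3-[(3E)-5-bromo-3-methylpent-3-en-1-yl]-2-methyloxiran-2-yl]methoxy}(tert-butyl)dimethylsilane | CC(C)(C)[Si](C)(C)OC[C@@]1(C)O[C@@H]1CC/C(C)=C/CBr | intermediate
8 | 2-acetylbutyrolactone | CC(=O)C1CCOC1=O | starting material
9 | sodium lithium dienolate (dianion) of 8 | [Li+].[Na+].C=C([O-])C1=C([O-])OCC1 | intermediate
10 | 3-[(4E)-7-[(2R,3R)-3-{[(tert-butyldimethylsilyl)oxy]methyl}-3-methyloxiran-2-yl]-5-methylhept-4-enoyl]oxolan-2-one | CC(C)(C)[Si](C)(C)OC[C@@]1(C)O[C@@H]1CC/C(C)=C/CCC(=O)C1CCOC1=O | intermediate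
11 | hydroxy spiro keto lactone (3-OH, 18-OTBS, C8 ketone, C9 spiro-γ-butyrolactone) | O=C1CC[C@@H]2[C@@](C)(CO[Si](C)(C)C(C)(C)C)[C@H](O)CC[C@@]2(C)[C@@]13CCOC3=O | intermediate
12 | 3-O-(imidazol-1-ylthiocarbonyl) derivative of 11 | O=C1CC[C@@H]2[C@@](C)(CO[Si](C)(C)C(C)(C)C)[C@H](OC(=S)n3ccnc3)CC[C@@]2(C)[C@@]14CCOC4=O | intermediate
13 | 3-deoxy spiro keto lactone | O=C1CC[C@@H]2[C@@](C)(CO[Si](C)(C)C(C)(C)C)CCC[C@@]2(C)[C@@]13CCOC3=O | intermediate
14 | 12-bromo-18-hydroxy-13,14,15,16,17-pentanor-ent-labdan-8-one | O=C1CC[C@@H]2[C@@](C)(CO)CCC[C@@]2(C)[C@@H]1CCBr | intermediate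
15 | 18-acetoxy-12-bromo-13,14,15,16,17-pentanor-ent-labdan-8-one | O=C1CC[C@@H]2[C@@](C)(COC(C)=O)CCC[C@@]2(C)[C@@H]1CCBr | intermediate
16 | methyl acetoacetate | CC(=O)CC(=O)OC | starting material
17 | methyl (E)-3-{[(trifluoromethyl)sulfonyl]oxy}but-2-enoate | COC(=O)/C=C(\C)OS(=O)(=O)C(F)(F)F | intermediate
18 | C12 alkylzinc bromide derived from 15 | O=C1CC[C@@H]2[C@@](C)(COC(C)=O)CCC[C@@]2(C)[C@@H]1CC[Zn]Br | intermediate
19 | methyl (13E)-18-acetoxy-8-oxo-17-nor-ent-labd-13-en-15-oate | O=C1CC[C@@H]2[C@@](C)(COC(C)=O)CCC[C@@]2(C)[C@@H]1CC/C(C)=C/C(=O)OC | intermediate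
20 | C8 trimethylsilyl enol ether (Δ7) of 19 | C[Si](C)(C)OC1=CC[C@@H]2[C@@](C)(COC(C)=O)CCC[C@@]2(C)[C@@H]1CC/C(C)=C/C(=O)OC | intermediate
21 | methyl (13E)-18-acetoxy-8-oxo-17-nor-ent-labda-6,13-dien-15-oate | O=C1C=C[C@@H]2[C@@](C)(COC(C)=O)CCC[C@@]2(C)[C@@H]1CC/C(C)=C/C(=O)OC | intermediate
22 | methyl (13E)-18-acetoxy-ent-labda-6,8(17),13-trien-15-oate | C=C1C=C[C@@H]2[C@@](C)(COC(C)=O)CCC[C@@]2(C)[C@@H]1CC/C(C)=C/C(=O)OC | target

Total step count: 14. Longest linear sequence: 13 steps (1–10 and 12–14; step 11 prepares the coupling partner).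

Steps most likely to fail

Step 7. The cyclisation may terminate through the enol oxygen or stop after ring A, because closure of the congested C9–C10 bond between two quaternary centres is slow; semipinacol rearrangement of the activated epoxide may also compete. The fallback sets out from 7 and builds the C9 quaternary centre only after the bicycle exists. Bromide 7 would alkylate the dianion of methyl acetoacetate (NaH, n-BuLi, THF) to give epoxy β-keto ester F1. SnCl4 cyclisation through this unhindered enol would give bicyclic β-keto ester F2 with a tertiary C9. Tsuji–Trost allylation (allyl methyl carbonate, Pd(PPh3)4, THF) from the face anti to the C10 methyl would give allyl keto ester F3. Ozonolysis (O3, then Me2S) would give aldehyde F4, and reduction of the aldehyde alone (NaBH4, MeOH, −78 °C) would give hydroxy ester F5. Lactonisation of F5 (PPTS) comes back to the route at 11.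

Step 12. Zinc insertion next to the ketone may be incomplete, the alkylzinc may be protonated, or β-hydride elimination may win at the alkylpalladium stage. The fallback sets out from 15 and avoids any preformed alkylmetal. Halide exchange (NaI, acetone) would give iodo keto acetate F6. A nickel-catalysed reductive cross-electrophile coupling of F6 with 17 (NiBr2·glyme, 4,4'-di-tert-butyl-2,2'-bipyridine, Mn, DMA), which forms the same C12–C13 bond by radical capture at nickel, comes back to the route at 19.

Step 13. Regio- or chemoselectivity of the kinetic enolisation may be lost (deprotonation at C9 or at the acetate), or the dehydrosilylation may stall. The fallback sets out from 19 and reverses the order of the endgame. Takai–Lombardo methylenation of 19 would give exocyclic alkene F7. Allylic hydroxylation (SeO2 cat., t-BuOOH) would give the axial C7 allylic alcohol F8. Anti-elimination of F8 toward C6 with Martin sulfurane comes back to the route at 22.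

Further compounds
F1 | step 7 | methyl (6E)-9-[(2R,3R)-3-{[(tert-butyldimethylsilyl)oxy]methyl}-3-methyloxiran-2-yl]-7-methyl-3-oxonon-6-enoate | CC(C)(C)[Si](C)(C)OC[C@@]1(C)O[C@@H]1CC/C(C)=C/CCC(=O)CC(=O)OC
F2 | step 7 | bicyclic β-keto ester (3-OH, 18-OTBS, C8 ketone, C9-H with equatorial CO2Me) | O=C1CC[C@@H]2[C@@](C)(CO[Si](C)(C)C(C)(C)C)[C@H](O)CC[C@@]2(C)[C@@H]1C(=O)OC
F3 | step 7 | C9-allyl bicyclic β-keto ester (allyl trans, CO2Me cis) | O=C1CC[C@@H]2[C@@](C)(CO[Si](C)(C)C(C)(C)C)[C@H](O)CC[C@@]2(C)[C@]1(CC=C)C(=O)OC
F4 | step 7 | C9-(2-oxoethyl) bicyclic β-keto ester | O=C1CC[C@@H]2[C@@](C)(CO[Si](C)(C)C(C)(C)C)[C@H](O)CC[C@@]2(C)[C@]1(CC=O)C(=O)OC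
F5 | step 7 | C9-(2-hydroxyethyl) bicyclic β-keto ester | O=C1CC[C@@H]2[C@@](C)(CO[Si](C)(C)C(C)(C)C)[C@H](O)CC[C@@]2(C)[C@]1(CCO)C(=O)OC
F6 | step 12 | 18-acetoxy-12-iodo-13,14,15,16,17-pentanor-ent-labdan-8-one | O=C1CC[C@@H]2[C@@](C)(COC(C)=O)CCC[C@@]2(C)[C@@H]1CCI
F7 | step 13 | methyl (13E)-18-acetoxy-ent-labda-8(17),13-dien-15-oate | C=C1CC[C@@H]2[C@@](C)(COC(C)=O)CCC[C@@]2(C)[C@@H]1CC/C(C)=C/C(=O)OC
F8 | step 13 | methyl (13E)-18-acetoxy-7-hydroxy-ent-labda-8(17),13-dien-15-oate (7-OH axial, trans to the C10 methyl) | C=C1[C@@H](O)C[C@@H]2[C@@](C)(COC(C)=O)CCC[C@@]2(C)[C@@H]1CC/C(C)=C/C(=O)OC
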